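**Retrosynthetic overview**
- Feature: the quaternary stereocentre C3 of the dodecadienone chain, with its vinyl group and the C2 methylene next to the C1 ketone, is read as an opened cyclopropylmethyl unit (the ring CH–CH2 bond cleaved).
- Last disconnections: the two MOM ethers, then the C1–C2 bond, made from a primary homoallyllithium and the N-methoxy-N-methylamide of 2,4-bis(methoxymethoxy)benzoic acid.
- The homoallyllithium comes from a cyclopropylmethyl iodide by lithium–iodine exchange and anionic ring opening toward the primary carbanion.
- Key disconnection: the two cyclopropane bonds from CH2 (out of CH2I2) to the 2,3-alkene of (2E,6E)-farnesol, hydroxyl-directed and ligand-controlled; this sets the C3 configuration.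
- Ring order: the cyclopropane is the only ring formed (step 2) and is opened again (step 6); the benzene ring is bought as methyl 2,4-dihydroxybenzoate.

Key step: step 2

Assumption: the dioxaborolane ligand is taken to show the same face preference with farnesol as with other allylic alcohols, so that the (4S,5S) ligand gives the (1R,2R) cyclopropane; the enantiomeric purity of the cyclopropylmethanol is to be checked (for example as its Mosher ester), and the (4R,5R) ligand would be used if the sense proved opposite.

**Step 1**
Reactants: 1 butylboronic acid; 2 (2S,3S)-2,3-dihydroxy-N,N,N′,N′-tetramethylbutanediamide (the tetramethyl diamide of D-tartaric acid)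
Product: 3 (4S,5S)-2-butyl-N,N,N′,N′-tetramethyl-1,3,2-dioxaborolane-4,5-dicarboxamide
Conditions: toluene, reflux, Dean–Stark trap
Reagents that add atoms: butylboronic acid (compound 1), CCCCB(O)O
Why: Boronic acids condense with 1,2-diols to five-membered boronic esters, and azeotropic removal of water should drive this esterification to completion without touching the two stereocentres of the diamide.

**Step 2**
Reactants: 4 (2E,6E)-farnesol; 5 diiodomethane; 3 (4S,5S)-dioxaborolane (1.2 equiv, chiral controller, not incorporated)
Product: 7 [(1R,2R)-2-[(3E)-4,8-dimethylnona-3,7-dien-1-yl]-2-methylcyclopropyl]methanol, via iodomethylzinc farnesoxide 6 (not isolated)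
Conditions: ZnEt2 (2.2 equiv), CH2I2 (4.4 equiv), DME (2.2 equiv), CH2Cl2, −10 °C; then 3 and 4 in CH2Cl2, −10 °C to rt; aq NH4Cl, then 2 M NaOH/30% H2O2 wash
Reagents that add atoms: diiodomethane (compound 5), ICI
Why: ZnEt2 and CH2I2 give Zn(CH2I)2 (held as its DME complex), which deprotonates 4 to the zinc alkoxide 6; the alkoxide oxygen binds to the boron of 3, the amide carbonyl groups hold the zinc carbenoid, and CH2 passes to the C2=C3 alkene through the butterfly transition state of a Simmons–Smith reaction. The closest known reaction is the dioxaborolane-mediated enantioselective Simmons–Smith cyclopropanation of allylic alcohols, which is established for trisubstituted substrates of the geraniol type. The three-membered ring closes by concerted syn [2+1] methylene transfer, so both new C–C bonds (CH2 to C2 and CH2 to C3 of farnesol) form at once. The relative configuration of the two new stereocentres follows from stereospecific syn addition to the E alkene (CH2OH cis to the ring methyl group), and the absolute configuration is set by the (4S,5S) ligand, which leaves one face of the bound alkene open. The step needs site selectivity among three trisubstituted alkenes and face selectivity at the allylic one: the hydroxyl group secures the first, because only the allylic alkene is reached by the alkoxide-bound carbenoid while the DME-complexed reagent attacks isolated alkenes slowly, and the ligand secures the second.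

**Step 3**
Reactants: 7 cyclopropylmethanol
Product: 8 (1R,2R)-1-[(3E)-4,8-dimethylnona-3,7-dien-1-yl]-2-(iodomethyl)-1-methylcyclopropane
Conditions: PPh3, imidazole, I2, CH2Cl2, 0 °C, dark; filtration through Et3N-deactivated silica; used at once
Reagents that add atoms: iodine, II
Why: In this Appel-type iodination the alkoxyphosphonium ion should be displaced by iodide in an SN2 step at the primary carbon under buffered, non-ionising conditions, so that neither stereocentre is touched and the ring-opening cyclopropylcarbinyl cation is avoided.

**Step 4**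
Reactants: 9 methyl 2,4-dihydroxybenzoate
Product: 10 methyl 2,4-bis(methoxymethoxy)benzoate
Conditions: NaH (2.5 equiv), MOMCl (2.5 equiv), DMF, 0 °C to rt
Reagents that add atoms: chloromethyl methyl ether, COCCl
Why: Williamson-type O-alkylation of both sodium phenoxides by the reactive α-chloro ether should be complete, since full deprotonation with NaH also frees the hydrogen-bonded ortho hydroxyl group.

**Step 5**
Reactants: 10 methyl 2,4-bis(methoxymethoxy)benzoate
Product: 11 N-methoxy-2,4-bis(methoxymethoxy)-N-methylbenzamide
Conditions: MeNH(OMe)·HCl (1.5 equiv), i-PrMgCl (3.0 equiv), THF, −20 to 0 °C; aq NH4Cl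
Reagents that add atoms: N,O-dimethylhydroxylamine hydrochloride, CNOC.Cl
Why: The chloromagnesium amide of N,O-dimethylhydroxylamine should convert the ester directly into the Weinreb amide (ester aminolysis), and the MOM ethers are inert to these basic conditions.

**Step 6**
Reactants: 8 cyclopropylmethyl iodide; 11 Weinreb amide (1.1 equiv)
Product: 15 (3R,6E)-1-[2,4-bis(methoxymethoxy)phenyl]-3-ethenyl-3,7,11-trimethyldodeca-6,10-dien-1-one, via cyclopropylmethyllithium 12 (not isolated), via homoallyllithium 13 (not isolated), via lithium hemiaminal alkoxide 14 (not isolated)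
Conditions: t-BuLi (2.0 equiv), pentane/Et2O 3:2, −78 °C; warm to 0 °C; recool to −78 °C, add 11 in Et2O, −78 to 0 °C; aq NH4Cl
Reagents that add atoms: none
Why: Lithium–iodine exchange of a primary iodide with t-BuLi at −78 °C runs through an ate complex without free radicals, the cyclopropylmethyllithium 12 should open on warming (cyclopropylcarbinyl-to-homoallyl anion rearrangement) at the bond to the ring CH2 because this gives the primary carbanion 13 instead of a tertiary one and leaves the quaternary stereocentre untouched, and 13 should add only once to 11 because the chelated adduct 14 persists until work-up (Weinreb ketone synthesis).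

**Step 7**
Reactants: 15 bis-MOM ketone
Product: 16 (3R,6E)-1-(2,4-dihydroxyphenyl)-3-ethenyl-3,7,11-trimethyldodeca-6,10-dien-1-one (CNP0157533.1)
Conditions: 1.25 M HCl in MeOH, THF, 0 °C to rt
Reagents that add atoms: none
Why: Acid-catalysed acetal cleavage (MOM ether removal) releases the methoxymethyl cation, which methanol traps as dimethoxymethane; dilute acid at or below room temperature should leave the trisubstituted alkenes, the vinyl group and the quaternary stereocentre unchanged.

**Compound list**
1 | butylboronic acid | CCCCB(O)O | starting material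
2 | (2S,3S)-2,3-dihydroxy-N,N,N′,N′-tetramethylbutanediamide | CN(C)C(=O)[C@@H](O)[C@H](O)C(=O)N(C)C | starting material
3 | (4S,5S)-2-butyl-N,N,N′,N′-tetramethyl-1,3,2-dioxaborolane-4,5-dicarboxamide | CCCCB1O[C@H](C(=O)N(C)C)[C@@H](C(=O)N(C)C)O1 | intermediate
4 | (2E,6E)-farnesol | CC(C)=CCC/C(C)=C/CC/C(C)=C/CO | starting material
5 | diiodomethane | ICI | starting material
6 | iodomethylzinc (2E,6E)-farnesoxide | CC(C)=CCC/C(C)=C/CC/C(C)=C/CO[Zn]CI | intermediate
7 | [(1R,2R)-2-[(3E)-4,8-dimethylnona-3,7-dien-1-yl]-2-methylcyclopropyl]methanol | OC[C@H]1[C@](C)(CC/C=C(\C)CCC=C(C)C)C1 | intermediate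
8 | (1R,2R)-1-[(3E)-4,8-dimethylnona-3,7-dien-1-yl]-2-(iodomethyl)-1-methylcyclopropane | IC[C@H]1[C@](C)(CC/C=C(\C)CCC=C(C)C)C1 | intermediate
9 | methyl 2,4-dihydroxybenzoate | COC(=O)c1ccc(O)cc1O | starting material
10 | methyl 2,4-bis(methoxymethoxy)benzoate | COC(=O)c1ccc(OCOC)cc1OCOC | intermediate
11 | N-methoxy-2,4-bis(methoxymethoxy)-N-methylbenzamide | CON(C)C(=O)c1ccc(OCOC)cc1OCOC | intermediate
12 | {[(1R,2R)-2-[(3E)-4,8-dimethylnona-3,7-dien-1-yl]-2-methylcyclopropyl]methyl}lithium | [Li]C[C@H]1[C@](C)(CC/C=C(\C)CCC=C(C)C)C1 | intermediate
13 | [(2S,5E)-2-ethenyl-2,6,10-trimethylundeca-5,9-dien-1-yl]lithium (same spatial arrangement as C3 of the target; the descriptor changes by priority only) | C=C[C@](C)(CC/C=C(\C)CCC=C(C)C)C[Li] | intermediate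
14 | lithium (3R,6E)-1-[2,4-bis(methoxymethoxy)phenyl]-3-ethenyl-1-[methoxy(methyl)amino]-3,7,11-trimethyldodeca-6,10-dien-1-olate (both C1 epimers) | C=C[C@](C)(CC/C=C(\C)CCC=C(C)C)CC(O[Li])(N(C)OC)c1ccc(OCOC)cc1OCOC | intermediate
15 | (3R,6E)-1-[2,4-bis(methoxymethoxy)phenyl]-3-ethenyl-3,7,11-trimethyldodeca-6,10-dien-1-one | C=C[C@](C)(CC/C=C(\C)CCC=C(C)C)CC(=O)c1ccc(OCOC)cc1OCOC | intermediate
16 | (3R,6E)-1-(2,4-dihydroxyphenyl)-3-ethenyl-3,7,11-trimethyldodeca-6,10-dien-1-one | C=C[C@](C)(CC/C=C(\C)CCC=C(C)C)CC(=O)c1ccc(O)cc1O | target

**Step count**
Total: 7 steps.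
Longest linear sequence: 5 steps (steps 1, 2, 3, 6 and 7: ligand 3 is made in step 1 and is a reactant of the key step, after which the sequence runs through 7, 8 and 15 to 16). The carbon skeleton itself passes through four steps from farnesol 4, and the aryl part through four steps from ester 9.

**Steps most likely to fail**

1. Step 6. The hindered primary lithium 13 may act as a base instead of adding to the amide carbonyl (metalation of the arene beside a MOM ether, or attack at the N-methoxy group with loss of formaldehyde). Fallback, setting out from Weinreb amide 11 and coming back at ketone 15: 11 is reduced with LiAlH4 (THF, 0 °C) to 2,4-bis(methoxymethoxy)benzaldehyde F2. Lithium 13, made as in step 6, should add to this more electrophilic carbonyl group at −78 °C and give the benzylic alcohol (3R,6E)-1-[2,4-bis(methoxymethoxy)phenyl]-3-ethenyl-3,7,11-trimethyldodeca-6,10-dien-1-ol F3 as a mixture of C1 epimers, which is of no consequence. Oxidation with Dess–Martin periodinane (NaHCO3, CH2Cl2) or MnO2 should then give 15.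

2. Step 3. Ionisation at the cyclopropylcarbinyl carbon during or after iodination would open the ring toward the tertiary homoallyl cation, and light-induced homolysis of the C–I bond may degrade 8 on storage. Fallback, setting out from alcohol 7 and coming back at cyclopropylmethyllithium 12: 7 is treated with PhSSPh and Bu3P (THF, rt) to give, by SN2 displacement of the alkoxyphosphonium ion with thiolate, {[(1R,2R)-2-[(3E)-4,8-dimethylnona-3,7-dien-1-yl]-2-methylcyclopropyl]methyl}(phenyl)sulfane F1, which has no ionisable bond and can be stored. Reductive lithiation of F1 with lithium 4,4′-di-tert-butylbiphenylide (THF, −78 °C) cleaves the C–S bond and should give 12, which is warmed and acylated as in step 6. Since a cyclopropylmethyl radical is passed through, an excess of the reductant at −78 °C is needed so that the second electron transfer outruns radical ring opening, and the enantiomeric purity of 15 is to be rechecked.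

3. Step 7. Acid may add to the two trisubstituted alkenes, or start a cation–olefin cyclisation, while the slower para MOM ether is still being cleaved. Fallback, setting out from ester 9 and coming back at target 16: 9 is silylated (TBSCl, imidazole, DMF) to methyl 2,4-bis(tert-butyldimethylsilyloxy)benzoate F4, which is converted as in step 5 into 2,4-bis(tert-butyldimethylsilyloxy)-N-methoxy-N-methylbenzamide F5. Acylation of lithium 13 with F5 as in step 6 should give (3R,6E)-1-[2,4-bis(tert-butyldimethylsilyloxy)phenyl]-3-ethenyl-3,7,11-trimethyldodeca-6,10-dien-1-one F6. Bu4NF buffered with AcOH (THF, 0 °C) should then remove both aryl silyl ethers without acid and give 16.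

**Further compounds**
F1 | step 3 | {[(1R,2R)-2-[(3E)-4,8-dimethylnona-3,7-dien-1-yl]-2-methylcyclopropyl]methyl}(phenyl)sulfane | c1ccccc1SC[C@H]1[C@](C)(CC/C=C(\C)CCC=C(C)C)C1
F2 | step 6 | 2,4-bis(methoxymethoxy)benzaldehyde | O=Cc1ccc(OCOC)cc1OCOC
F3 | step 6 | (3R,6E)-1-[2,4-bis(methoxymethoxy)phenyl]-3-ethenyl-3,7,11-trimethyldodeca-6,10-dien-1-ol (both C1 epimers) | C=C[C@](C)(CC/C=C(\C)CCC=C(C)C)CC(O)c1ccc(OCOC)cc1OCOC
F4 | step 7 | methyl 2,4-bis(tert-butyldimethylsilyloxy)benzoate | COC(=O)c1ccc(O[Si](C)(C)C(C)(C)C)cc1O[Si](C)(C)C(C)(C)C
F5 | step 7 | 2,4-bis(tert-butyldimethylsilyloxy)-N-methoxy-N-methylbenzamide | CON(C)C(=O)c1ccc(O[Si](C)(C)C(C)(C)C)cc1O[Si](C)(C)C(C)(C)C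
F6 | step 7 | (3R,6E)-1-[2,4-bis(tert-butyldimethylsilyloxy)phenyl]-3-ethenyl-3,7,11-trimethyldodeca-6,10-dien-1-one | C=C[C@](C)(CC/C=C(\C)CCC=C(C)C)CC(=O)c1ccc(O[Si](C)(C)C(C)(C)C)cc1O[Si](C)(C)C(C)(C)C
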